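## Retrosynthetic overview

1. Numbering as in halimanes: ring A = C1–C5 and C10, ring B = C5–C10, side chain C11–C16, C17 on C8, C18/C19 on C4, C20 on C9.
2. Late stage: the C7 acetate comes from the 6,7-cis-diol, the diol from the C6=C7 alkene of a ring B 5(10),6-diene (OsO4 anti to C17); C13 comes from a Sharpless epoxy alcohol (C12–C13 by B-alkyl Suzuki coupling); C20 comes from methylation of the C9 acid dianion anti to C17.
3. Key disconnection: the C6–C7 bond (ring B) and the C4–C5 bond (ring A) are made in one cationic cascade from a monocyclic 1-ethenyl-2,2-dimethylcyclopentane carrying a methylsuccinic anhydride on its quaternary carbon C10. The C7 acylium adds to the vinyl terminus C6 (ring B closes, spiro at C10), C4 shifts from C10 to C5 (the cyclopentane becomes the six-membered ring A), and loss of H5 gives C5=C10.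
4. Enabling feature: the gem-dimethyl carbon C4 is bonded to C5, and C5 is both an alkene carbon of the ring fusion and β to the oxygenated C7. A C5 cation is therefore reachable by acylation at C6, directly beside a quaternary C10 that holds the tertiary C4 in a strained five-membered ring.
5. Order of rings: the cyclopentane is bought (2,2-dimethylcyclopentanone); ring B closes and ring A forms by ring expansion in the same step. The cascade precursor is assembled by Evans alkylation (C8) and Ireland–Claisen rearrangement (C9–C10).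

Key step: step 7

## Route

Step 1
Reactants: 1 2,2-dimethylcyclopentan-1-one; 2 triethyl phosphonoacetate
Product: 3 ethyl (2E)-2-(2,2-dimethylcyclopentylidene)acetate
Conditions: NaH, THF, 0 °C to reflux
Reagents that add atoms: none
Why: Horner–Wadsworth–Emmons olefination of the hindered ketone should place the ester trans to the gem-dimethyl carbon (the alkene geometry has no consequence later).

Step 2
Reactants: 3 ethyl (2E)-2-(2,2-dimethylcyclopentylidene)acetate
Product: 4 (2E)-2-(2,2-dimethylcyclopentylidene)ethan-1-ol
Conditions: iBu2AlH, CH2Cl2, −78 °C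
Reagents that add atoms: none
Why: 1,2-reduction of the conjugated ester by the aluminium hydride should give the allylic alcohol and leave the alkene untouched.

Step 3
Reactants: 4 (2E)-2-(2,2-dimethylcyclopentylidene)ethan-1-ol; 5 bromoacetyl bromide
Product: 6 (2E)-2-(2,2-dimethylcyclopentylidene)ethyl 2-bromoacetate
Conditions: pyridine, CH2Cl2, 0 °C
Reagents that add atoms: none
Why: O-acylation of a primary allylic alcohol by an acid bromide.

Step 4
Reactants: 6 (2E)-2-(2,2-dimethylcyclopentylidene)ethyl 2-bromoacetate; 7 (4R)-4-benzyl-3-propanoyl-1,3-oxazolidin-2-one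
Product: 8 (4R)-4-benzyl-3-[(2S)-4-{[(2E)-2-(2,2-dimethylcyclopentylidene)ethyl]oxy}-2-methyl-4-oxobutanoyl]-1,3-oxazolidin-2-one
Conditions: NaN(SiMe3)2, THF, −78 °C; then 6, −78 to −40 °C
Reagents that add atoms: none
Why: Evans alkylation; the chelated sodium (Z)-enolate is alkylated by the bromoacetate on the face away from the benzyl group, which sets C8 as S.

Step 5
Reactants: 8 the acylated oxazolidinone
Product: 9 (2S)-4-{[(2E)-2-(2,2-dimethylcyclopentylidene)ethyl]oxy}-2-methyl-4-oxobutanoic acid
Conditions: LiOH, H2O2, THF/H2O, 0 °C; Na2SO3; HCl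
Reagents that add atoms: hydrogen peroxide (as LiOOH), OO
Why: lithium hydroperoxide should attack the exocyclic imide carbonyl much faster than the alkyl ester, freeing the C7 acid and the auxiliary without epimerising C8.

Step 6
Reactants: 9 (2S)-4-{[(2E)-2-(2,2-dimethylcyclopentylidene)ethyl]oxy}-2-methyl-4-oxobutanoic acid
Product: 10 (2S)-3-(1-ethenyl-2,2-dimethylcyclopentyl)-2-methylbutanedioic acid (mixture of epimers at C3 and at the ring carbon, i.e. C9 and C10)
Conditions: LiN(iPr)2 (2.2 equiv), Me3SiCl, THF, −78 to 50 °C; aq. HCl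
Reagents that add atoms: none
Why: Ireland–Claisen rearrangement; the carboxylate protects C8, the ester enolate forms at C9, and the [3,3] shift of its silyl ketene acetal forms the C9–C10 bond and the quaternary C10 with its vinyl group (C9 and C10 arise as mixtures and are both erased later).

Step 7
Reactants: 10 (2S)-3-(1-ethenyl-2,2-dimethylcyclopentyl)-2-methylbutanedioic acid
Product: 12 (8S)-7-oxo-12,13,14,15,16,20-hexanorhalim-5(10)-en-11-oic acid (both C9 epimers), via cyclic anhydride 11 (not isolated)
Conditions: (CF3CO)2O, CH2Cl2, 0 °C, then evaporation; SnCl4, CH2Cl2, −78 to −20 °C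
Reagents that add atoms: none
Why: Proposed new method: SnCl4 opens the anhydride at the less hindered C7 carbonyl to an acylium ion, which adds to the terminal carbon C6 of the vinyl group on C10 (cationic 6-endo closure of ring B, charge at the more substituted C5). That C5 cation is secondary, β to the new carbonyl and next to the quaternary C10, so the C10–C4 bond is expected to shift to C5 as the C6–C7 bond forms (1,2-alkyl shift, ring expansion of the cyclopentane to the six-membered ring A), leaving a tertiary cation at C10 that loses H5 to give the tetrasubstituted C5=C10 alkene. The closest known reactions are the intramolecular acylation of alkenes by alkenoyl chlorides or anhydrides (hex-5-enoyl chloride to cyclohexenone) and the Wagner–Meerwein ring expansion of cyclopentylcarbinyl cations; their union in one cascade is what is new. No stereocentre is made: C8 is not touched (no base, low temperature), and the mixed centres C9 and C10 do not matter, because C10 becomes trigonal and C9 is set in step 10. The step needs acylation by C7 and not by C11, which the ring size secures (six- against five-membered), and migration of C4 and not of C1 or C9, which the substrate secures through the tertiary nature of C4 and the strain released only when a ring bond of the cyclopentane moves. The anti addition across C5=C6 keeps the C9 carboxylate away from the reacting lobe at C5, and the anhydride leaves that carboxyl free on C9 for steps 10 to 13.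

Step 8
Reactants: 12 (8S)-7-oxo-12,13,14,15,16,20-hexanorhalim-5(10)-en-11-oic acid
Product: 13 (8S)-7-(trifluoromethylsulfonyloxy)-12,13,14,15,16,20-hexanorhalima-5(10),6-dien-11-oic acid (both C9 epimers)
Conditions: KN(SiMe3)2 (2.2 equiv), THF, −78 °C; PhNTf2; aq. HCl
Reagents that add atoms: N-phenylbis(trifluoromethanesulfonimide), O=S(=O)(N(c1ccccc1)S(=O)(=O)C(F)(F)F)C(F)(F)F
Why: after the carboxylate forms, the C6 protons (α to the ketone and allylic) should be removed in preference to the tertiary C8 proton, and O-sulfonylation of the extended enolate gives the dienyl triflate without touching C8.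

Step 9
Reactants: 13 the dienyl triflate
Product: 14 (8R)-12,13,14,15,16,20-hexanorhalima-5(10),6-dien-11-oic acid (both C9 epimers; C8 geometry unchanged, only the CIP label changes)
Conditions: Pd(OAc)2 (cat.), PPh3, Et3N, HCO2H, DMF, 60 °C
Reagents that add atoms: none
Why: palladium-catalysed formate reduction of an enol triflate (oxidative addition, hydride transfer from formate, reductive elimination) should give the ring B 5(10),6-diene.

Step 10
Reactants: 14 (8R)-12,13,14,15,16,20-hexanorhalima-5(10),6-dien-11-oic acid
Product: 15 (8R,9R)-12,13,14,15,16-pentanorhalima-5(10),6-dien-11-oic acid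
Conditions: LiN(iPr)2 (2.3 equiv), THF, −78 to 0 °C; MeI, −78 °C; aq. HCl
Reagents that add atoms: iodomethane, CI
Why: α-alkylation of the carboxylic acid dianion (extended enediolate, C9 planar, so both C9 epimers converge); MeI should enter on the face away from the adjacent C17 methyl, which sets C9 as R with C20 trans to C17.

Step 11
Reactants: 15 (8R,9R)-12,13,14,15,16-pentanorhalima-5(10),6-dien-11-oic acid
Product: 16 (8R,9R)-12,13,14,15,16-pentanorhalima-5(10),6-dien-11-ol
Conditions: LiAlH4, THF, reflux
Reagents that add atoms: none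
Why: hydride reduction of the hindered carboxylic acid to the primary alcohol; the diene is inert to LiAlH4.

Step 12
Reactants: 16 (8R,9R)-12,13,14,15,16-pentanorhalima-5(10),6-dien-11-ol
Product: 17 (8R,9R)-12,13,14,15,16-pentanorhalima-5(10),6-dien-11-al
Conditions: Dess–Martin periodinane, NaHCO3, CH2Cl2, 0 °C to rt
Reagents that add atoms: none
Why: Dess–Martin oxidation of a primary alcohol; the aldehyde has a quaternary α-carbon and cannot epimerise.

Step 13
Reactants: 17 (8R,9R)-12,13,14,15,16-pentanorhalima-5(10),6-dien-11-al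
Product: 18 (8R,9R)-13,14,15,16-tetranorhalima-5(10),6,11-triene
Conditions: Ph3PCH3Br, KN(SiMe3)2, THF, 0 °C to rt
Reagents that add atoms: methyltriphenylphosphonium bromide, C[P+](c1ccccc1)(c1ccccc1)c1ccccc1.[Br-]
Why: Wittig methylenation; the small ylide should reach the neopentyl aldehyde and give the C11=C12 vinyl group.

Step 14
Reactants: 19 but-2-yn-1-ol
Product: 21 (2Z)-3-iodobut-2-en-1-ol, via cyclic vinylalanate 20 (not isolated)
Conditions: NaAlH2(OCH2CH2OMe)2, THF, 0 °C; then I2, −78 °C to rt
Reagents that add atoms: iodine, II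
Why: hydroxyl-directed trans-hydroalumination of the propargylic alcohol places aluminium on C3 cis to the CH2O group, and iodinolysis with retention gives the Z-iodide.

Step 15
Reactants: 18 (8R,9R)-13,14,15,16-tetranorhalima-5(10),6,11-triene; 21 (2Z)-3-iodobut-2-en-1-ol
Product: 23 (8R,9R,13Z)-halima-5(10),6,13-trien-15-ol, via B-alkyl borane 22 (not isolated)
Conditions: 9-BBN, THF, rt; then 21, PdCl2(dppf), AsPh3, Cs2CO3, DMF/H2O, rt
Reagents that add atoms: none
Why: 9-BBN should add only to the monosubstituted vinyl group (boron on C12), and B-alkyl Suzuki–Miyaura coupling with the vinyl iodide forms C12–C13 with retention of the Z geometry.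

Step 16
Reactants: 23 (8R,9R,13Z)-halima-5(10),6,13-trien-15-ol
Product: 24 (8R,9R,13R,14S)-13,14-epoxyhalima-5(10),6-dien-15-ol
Conditions: Ti(OiPr)4, L-(+)-diethyl tartrate, tBuOOH, 4 Å MS, CH2Cl2, −20 °C
Reagents that add atoms: tert-butyl hydroperoxide, CC(C)(C)OO
Why: Sharpless asymmetric epoxidation; only the allylic alcohol alkene reacts, and L-(+)-tartrate should deliver oxygen to the face of the Z-allylic alcohol that gives the (13R,14S)-epoxide, by reagent control far from the ring stereocentres.

Step 17
Reactants: 24 (8R,9R,13R,14S)-13,14-epoxyhalima-5(10),6-dien-15-ol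
Product: 25 (6S,7R,8S,9R,13R,14S)-13,14-epoxyhalim-5(10)-ene-6,7,15-triol
Conditions: OsO4 (cat.), NMO, acetone/H2O, 0 °C to rt
Reagents that add atoms: N-methylmorpholine N-oxide, C[N+]1([O-])CCOCC1; water, O (both oxygens are delivered through OsO4, O=[Os](=O)(=O)=O)
Why: Upjohn dihydroxylation; only C6=C7 should react (C5=C10 is tetrasubstituted and flanked by two quaternary carbons), and OsO4 should add to the face opposite the allylic C17 methyl, giving the 6,7-cis-diol trans to C17 (6S,7R).

Step 18
Reactants: 25 (6S,7R,8S,9R,13R,14S)-13,14-epoxyhalim-5(10)-ene-6,7,15-triol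
Product: 26 (6S,7R,8S,9R,13R,14R)-13,14-epoxy-15-iodohalim-5(10)-ene-6,7-diol
Conditions: PPh3, I2, imidazole, CH2Cl2, 0 °C
Reagents that add atoms: iodine, II
Why: Appel iodination should be selective for the primary C15 hydroxyl over the two hindered secondary ring hydroxyls (same geometry at C14, the CIP label changes).

Step 19
Reactants: 26 (6S,7R,8S,9R,13R,14R)-13,14-epoxy-15-iodohalim-5(10)-ene-6,7-diol
Product: 27 (6S,7R,8S,9R,13R)-halima-5(10),14-diene-6,7,13-triol
Conditions: Zn, EtOH, reflux; aq. NH4Cl
Reagents that add atoms: none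
Why: zinc inserts into the C–I bond and the neighbouring epoxide opens (reductive elimination), which gives the C14=C15 vinyl group and the tertiary C13 alcohol with its C–O bond, and so the 13R configuration, untouched.

Step 20
Reactants: 27 (6S,7R,8S,9R,13R)-halima-5(10),14-diene-6,7,13-triol
Product: 28 (6S,7R,8S,9R,13R)-6,13-dihydroxyhalima-5(10),14-dien-7-yl acetate (CNP0126002.3)
Conditions: Ac2O (1.1 equiv), pyridine, CH2Cl2, −20 to 0 °C
Reagents that add atoms: acetic anhydride, CC(=O)OC(C)=O
Why: selective acylation; the C7 hydroxyl is equatorial and the least hindered, the C6 hydroxyl is pseudoaxial beside the C4 gem-dimethyl group and the C13 hydroxyl is tertiary.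

## Compound list

1 | 2,2-dimethylcyclopentan-1-one | CC1(C)CCCC1=O | starting material
2 | triethyl phosphonoacetate | CCOC(=O)CP(=O)(OCC)OCC | starting material
3 | ethyl (2E)-2-(2,2-dimethylcyclopentylidene)acetate | CCOC(=O)/C=C1/C(C)(C)CCC1 | intermediate
4 | (2E)-2-(2,2-dimethylcyclopentylidene)ethan-1-ol | OC/C=C1/C(C)(C)CCC1 | intermediate
5 | bromoacetyl bromide | BrCC(Br)=O | starting material
6 | (2E)-2-(2,2-dimethylcyclopentylidene)ethyl 2-bromoacetate | BrCC(=O)OC/C=C1/C(C)(C)CCC1 | intermediate
7 | (4R)-4-benzyl-3-propanoyl-1,3-oxazolidin-2-one | CCC(=O)N1[C@H](Cc2ccccc2)COC1=O | starting material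
8 | (4R)-4-benzyl-3-[(2S)-4-{[(2E)-2-(2,2-dimethylcyclopentylidene)ethyl]oxy}-2-methyl-4-oxobutanoyl]-1,3-oxazolidin-2-one | C[C@@H](CC(=O)OC/C=C1/C(C)(C)CCC1)C(=O)N1[C@H](Cc2ccccc2)COC1=O | intermediate
9 | (2S)-4-{[(2E)-2-(2,2-dimethylcyclopentylidene)ethyl]oxy}-2-methyl-4-oxobutanoic acid | C[C@@H](CC(=O)OC/C=C1/C(C)(C)CCC1)C(O)=O | intermediate
10 | (2S)-3-(1-ethenyl-2,2-dimethylcyclopentyl)-2-methylbutanedioic acid (epimers at C9 and C10) | C[C@@H](C(C(O)=O)C1(C=C)CCCC1(C)C)C(O)=O | intermediate
11 | (3S)-4-(1-ethenyl-2,2-dimethylcyclopentyl)-3-methyloxolane-2,5-dione (cyclic anhydride, same epimer mixture) | C[C@H]1C(C2(C=C)CCCC2(C)C)C(=O)OC1=O | intermediate (not isolated)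
12 | (8S)-7-oxo-12,13,14,15,16,20-hexanorhalim-5(10)-en-11-oic acid (C9 epimers) | O=C1CC2=C(CCCC2(C)C)C(C(O)=O)[C@@H]1C | intermediate
13 | (8S)-7-(trifluoromethylsulfonyloxy)-12,13,14,15,16,20-hexanorhalima-5(10),6-dien-11-oic acid (C9 epimers) | OC(=O)C1C2=C(C=C(OS(=O)(=O)C(F)(F)F)[C@H]1C)C(C)(C)CCC2 | intermediate
14 | (8R)-12,13,14,15,16,20-hexanorhalima-5(10),6-dien-11-oic acid (C9 epimers) | OC(=O)C1C2=C(C=C[C@H]1C)C(C)(C)CCC2 | intermediate
15 | (8R,9R)-12,13,14,15,16-pentanorhalima-5(10),6-dien-11-oic acid | OC(=O)[C@@]1(C)C2=C(C=C[C@H]1C)C(C)(C)CCC2 | intermediate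
16 | (8R,9R)-12,13,14,15,16-pentanorhalima-5(10),6-dien-11-ol | OC[C@@]1(C)C2=C(C=C[C@H]1C)C(C)(C)CCC2 | intermediate
17 | (8R,9R)-12,13,14,15,16-pentanorhalima-5(10),6-dien-11-al | O=C[C@@]1(C)C2=C(C=C[C@H]1C)C(C)(C)CCC2 | intermediate
18 | (8R,9R)-13,14,15,16-tetranorhalima-5(10),6,11-triene | C=C[C@@]1(C)C2=C(C=C[C@H]1C)C(C)(C)CCC2 | intermediate
19 | but-2-yn-1-ol | CC#CCO | starting material
20 | sodium 2,2-bis(2-methoxyethoxy)-3-methyl-2,5-dihydro-1,2-oxaluminol-2-uide (cyclic vinylalanate) | CC1=CCO[Al-]1(OCCOC)OCCOC.[Na+] | intermediate (not isolated)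
21 | (2Z)-3-iodobut-2-en-1-ol | C/C(I)=C/CO | intermediate
22 | 9-[(8R,9R)-13,14,15,16-tetranorhalima-5(10),6-dien-12-yl]-9-borabicyclo[3.3.1]nonane | C1CCC2CCCC1B2CC[C@@]1(C)C2=C(C=C[C@H]1C)C(C)(C)CCC2 | intermediate (not isolated)
23 | (8R,9R,13Z)-halima-5(10),6,13-trien-15-ol | OC/C=C(/C)CC[C@@]1(C)C2=C(C=C[C@H]1C)C(C)(C)CCC2 | intermediate
24 | (8R,9R,13R,14S)-13,14-epoxyhalima-5(10),6-dien-15-ol | OC[C@@H]3O[C@]3(C)CC[C@@]1(C)C2=C(C=C[C@H]1C)C(C)(C)CCC2 | intermediate
25 | (6S,7R,8S,9R,13R,14S)-13,14-epoxyhalim-5(10)-ene-6,7,15-triol | OC[C@@H]3O[C@]3(C)CC[C@@]1(C)C2=C([C@H](O)[C@H](O)[C@H]1C)C(C)(C)CCC2 | intermediate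
26 | (6S,7R,8S,9R,13R,14R)-13,14-epoxy-15-iodohalim-5(10)-ene-6,7-diol | IC[C@@H]3O[C@]3(C)CC[C@@]1(C)C2=C([C@H](O)[C@H](O)[C@H]1C)C(C)(C)CCC2 | intermediate
27 | (6S,7R,8S,9R,13R)-halima-5(10),14-diene-6,7,13-triol | C=C[C@](C)(O)CC[C@@]1(C)C2=C([C@H](O)[C@H](O)[C@H]1C)C(C)(C)CCC2 | intermediate
28 | (6S,7R,8S,9R,13R)-6,13-dihydroxyhalima-5(10),14-dien-7-yl acetate | C=C[C@](C)(O)CC[C@@]1(C)C2=C([C@H](O)[C@H](OC(C)=O)[C@H]1C)C(C)(C)CCC2 | target

## Step count and risks

Total steps: 20. Longest linear sequence: 19 steps (steps 1–13 and 15–20, from 2,2-dimethylcyclopentanone); step 14 is a one-step side branch.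

Steps most likely to fail:

Step 7 (proposed new method). The cascade may stop at the spiro stage if the C5 cation is captured by chloride or by the C9 carboxylate, or loses a C6 proton, before C4 has shifted. The fallback uses known reactions only and sets out from diacid 10. The diacid is cyclised on purpose to the spiro compound [(CF3CO)2O; AlCl3, CH2Cl2; then Et3N to remove HCl], which should give the spiro enone acid F1. Luche reduction (NaBH4, CeCl3·7H2O, MeOH) should convert it into the spiro allylic alcohol F2. p-Toluenesulfonic acid in warm benzene should ionise F2 to the C5–C6–C7 allyl cation, whose productive outlet is the 1,2-shift of C4 followed by loss of H5. The product is diene acid 14, where the route continues (steps 8 and 9 are then not needed).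

Step 6. The [3,3] shift has to build a quaternary carbon (C10) beside the gem-dimethyl carbon and starts from a dianion. Slow rearrangement with loss of the silyl ketene acetal, or partial epimerisation at C8, are the likely failures. The fallback sets out from alcohol 4. Heating with triethyl orthoacetate and a trace of propionic acid (Johnson–Claisen rearrangement) should give the ester F3. Its lithium enolate is alkylated with ethyl (S)-2-(trifluoromethylsulfonyloxy)propanoate (from ethyl L-lactate; SN2 with inversion, which gives the 8S configuration) to the diester F4. Saponification with LiOH returns to diacid 10.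

Step 20. Acylation at the wrong hydroxyl, double acylation, or acyl migration between the cis-hydroxyls may erode the regioselectivity. The fallback sets out from triol 27. Heating with Bu2SnO in toluene with removal of water should give the 6,7-O-dibutylstannylene acetal F5. Acetyl chloride at 0 °C should then acylate the equatorial C7 oxygen and return to 28.

Further compounds
F1 | step 7 | (9S)-1,1,9-trimethyl-8-oxospiro[4.5]dec-6-ene-10-carboxylic acid (spiro enone acid, epimers at C5 and C10 of the spiro numbering) | O=C1C=CC2(CCCC2(C)C)C(C(O)=O)[C@@H]1C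
F2 | step 7 | (9S)-8-hydroxy-1,1,9-trimethylspiro[4.5]dec-6-ene-10-carboxylic acid (spiro allylic alcohol, epimers at C5, C8 and C10 of the spiro numbering) | OC1C=CC2(CCCC2(C)C)C(C(O)=O)[C@@H]1C
F3 | step 6 | ethyl 2-(1-ethenyl-2,2-dimethylcyclopentyl)acetate (racemic) | CCOC(=O)CC1(C=C)CCCC1(C)C
F4 | step 6 | diethyl (2S)-3-(1-ethenyl-2,2-dimethylcyclopentyl)-2-methylbutanedioate (epimers at C3 and at the ring carbon) | CCOC(=O)C(C1(C=C)CCCC1(C)C)[C@H](C)C(=O)OCC
F5 | step 20 | 6,7-O-dibutylstannylene acetal of (6S,7R,8S,9R,13R)-halima-5(10),14-diene-6,7,13-triol | C=C[C@](C)(O)CC[C@@]1(C)C2=C([C@@H]3O[Sn](CCCC)(CCCC)O[C@@H]3[C@H]1C)C(C)(C)CCC2
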